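**Retrosynthetic overview**
1. Target ⇒ olefin cross-metathesis then hydrogenation (inside the C10 tether) joining a hexenyl lactone diacid and a heptenyl benzyl (R)-malate; the benzyl ester falls in the same hydrogenation.
2. Lactone diacid ⇒ nitro lactone acid (CH2NO2 as latent CO2H) ⇒ key step: tartrate-controlled hydroxylation and Baeyer–Villiger-type ring expansion (1,2-acyl shift from C to O) of a 3-substituted cyclopentane-1,2-dione.
3. Dione ⇒ cyclopentane-1,2-dione + (E)-1-nitrohepta-1,6-diene (thiourea-catalysed Michael addition sets the CH centre) ⇐ hex-5-enal + nitromethane.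
4. Malate arm ⇒ 7-bromohept-1-ene + 4-benzyl (R)-malate ⇐ benzyl hydrogen fumarate by a new boron-tethered enantioselective hydration ⇐ maleic anhydride + benzyl alcohol.
5. Ring order: bought carbocycle → transient six-membered anhydride → γ-lactone (the only ring of the target), all within step 3.

Assumption: the catalyst enantiomer named in step 3 is that predicted by the closest published facial model; its sense is checked on the first run and the mirror-image catalyst is used if it is opposite. In steps 2 and 6 the sense of induction is to be established on the first run.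

**Step 1**
Reactants: 1 hex-5-enal; 2 nitromethane
Product: 5 (1E)-1-nitrohepta-1,6-diene, via nitro alcohol 3 (not isolated), via nitro mesylate 4 (not isolated)
Conditions: MeNO2 (5 equiv), tBuOK (5 mol%), THF/tBuOH, 0 °C to rt; concentrate; then MsCl (1.2 equiv), Et3N (2.5 equiv), CH2Cl2, 0 °C
Reagents that add atoms: none
Why: Henry addition followed by E1cB elimination of the mesylate gives the conjugated (E)-nitroalkene, and the remote terminal olefin is inert.

**Step 2**
Reactants: 5 (1E)-1-nitrohepta-1,6-diene; 6 cyclopentane-1,2-dione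
Product: 7 2-hydroxy-3-[(2R)-1-nitrohept-6-en-2-yl]cyclopent-2-en-1-one
Conditions: Takemoto thiourea, 1-[3,5-bis(trifluoromethyl)phenyl]-3-[trans-2-(dimethylamino)cyclohexyl]thiourea (10 mol%; the enantiomer that gives (R)-7), toluene, −20 °C to rt
Reagents that add atoms: none
Why: Organocatalytic Michael addition in which the thiourea binds the nitro group and the amine deprotonates the enol of 6, so C3 attacks one face of the nitroalkene and sets the (R) CH centre; the product re-enolises, so no ring stereocentre arises.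

**Step 3 (key step)**
Reactants: 7 2-hydroxy-3-[(2R)-1-nitrohept-6-en-2-yl]cyclopent-2-en-1-one
Product: 10 (2R)-2-[(2S)-1-nitrohept-6-en-2-yl]-5-oxooxolane-2-carboxylic acid, via hydroxy dione 8 (not isolated), via cyclic anhydride 9 (not isolated)
Conditions: Ti(OiPr)4 (1.0 equiv), (+)-diethyl L-tartrate (1.6 equiv), tBuOOH (2.5 equiv), 4 Å MS, CH2Cl2, −20 °C, 3 d; then aq. citric acid, 1 M HCl, rt
Reagents that add atoms: tert-butyl hydroperoxide, CC(C)(C)OO
Why: The titanium-bound enol is hydroxylated at C3 under tartrate (reagent) control, setting the quaternary centre as R; peroxide addition to the 1,2-dione then triggers a Baeyer–Villiger-type 1,2-acyl shift that expands the carbocycle to anhydride 9, which the tertiary alkoxide opens to the γ-lactone acid (asymmetric oxidative ring expansion of 3-alkylcyclopentane-1,2-diones).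

**Step 4**
Reactants: 10 (2R)-2-[(2S)-1-nitrohept-6-en-2-yl]-5-oxooxolane-2-carboxylic acid
Product: 11 (2R)-2-[(1R)-1-carboxyhex-5-en-1-yl]-5-oxooxolane-2-carboxylic acid
Conditions: NaNO2 (3 equiv), AcOH (10 equiv), DMSO, 35 °C
Reagents that add atoms: sodium nitrite, [Na+].[O-]N=O; water, O
Why: Nitrosative Nef-type oxidation of the primary nitroalkane to the carboxylic acid via the nitrolic acid is mild and does not epimerise the adjacent centre (the descriptor changes from S to R only through CIP priorities); lactone, acid and terminal olefin survive.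

**Step 5**
Reactants: 12 maleic anhydride; 13 benzyl alcohol
Product: 15 (2E)-4-(benzyloxy)-4-oxobut-2-enoic acid, via benzyl hydrogen maleate 14 (not isolated)
Conditions: toluene, 80 °C; then AcCl (5 mol%), 80 °C; crystallise
Reagents that add atoms: none
Why: Alcoholysis of the anhydride gives the half ester, and acyl chloride/HCl-catalysed Z-to-E isomerisation delivers the crystalline fumarate half ester.

**Step 6 (new reaction)**
Reactants: 15 (2E)-4-(benzyloxy)-4-oxobut-2-enoic acid
Product: 17 (2R)-4-(benzyloxy)-2-hydroxy-4-oxobutanoic acid, via dioxaborolanone 16 (not isolated)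
Conditions: PhB(OH)2 (1.2 equiv), 9-amino(9-deoxy)epi-quinidine- or 9-amino(9-deoxy)epi-quinine-derived 3,5-bis(trifluoromethyl)phenyl thiourea (10 mol%; the pseudo-enantiomer that gives the (R)-alcohol), 4 Å MS, toluene, 50 °C; then pinacol (1.5 equiv), rt
Reagents that add atoms: phenylboronic acid, OB(O)c1ccccc1
Why: Proposed new method: the free carboxyl group of 15 condenses with PhB(OH)2 to an acyloxyboron hemi-anhydride, the quinuclidine nitrogen converts it into a chiral tetrahedral borate, and its B–OH is delivered intramolecularly (5-exo-trig oxa-Michael) to C2, which is β to the thiourea-bound benzyl ester, so the tether fixes the regiochemistry, the chiral ion pair selects the face, and the stable dioxaborolanone 16 makes the hydration irreversible; the closest known reaction types are the amine–thiourea-catalysed boronic acid hemiester oxa-Michael hydration of γ-hydroxy enones and boronic acid activation of α,β-unsaturated carboxylic acids.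

**Step 7**
Reactants: 17 (2R)-4-(benzyloxy)-2-hydroxy-4-oxobutanoic acid; 18 7-bromohept-1-ene
Product: 19 4-benzyl 1-(hept-6-en-1-yl) (2R)-2-hydroxybutanedioate
Conditions: KHCO3 (1.1 equiv), Bu4NI (10 mol%), DMF, 45 °C
Reagents that add atoms: none
Why: SN2 O-alkylation of the carboxylate by the primary bromide; bicarbonate deprotonates only the acid, so the hydroxyl, the benzyl ester and the stereocentre are untouched.

**Step 8**
Reactants: 11 (2R)-2-[(1R)-1-carboxyhex-5-en-1-yl]-5-oxooxolane-2-carboxylic acid; 19 4-benzyl 1-(hept-6-en-1-yl) (2R)-2-hydroxybutanedioate (2.5 equiv)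
Product: 21 (2R)-2-[(1R)-1-carboxy-11-{[(2R)-3-carboxy-2-hydroxypropanoyl]oxy}undecyl]-5-oxooxolane-2-carboxylic acid, via cross-metathesis olefin 20 (not isolated)
Conditions: second-generation Hoveyda–Grubbs catalyst, RuCl2(SIMes)(=CH-C6H4-2-OiPr) (5 mol%), EtOAc, 45 °C, N2 sweep; filter through Celite; then 10% Pd/C, H2 (1 atm), EtOAc/EtOH, rt; reverse-phase HPLC
Reagents that add atoms: none
Why: Olefin cross-metathesis of two unhindered terminal alkenes (excess 19) builds the C10 tether, and the heterogeneous hydrogenation saturates the new olefin and hydrogenolyses the benzyl ester without touching any stereocentre, the lactone or the malate ester.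

**Compound list**
1 | hex-5-enal | C=CCCCC=O | starting material
2 | nitromethane | C[N+](=O)[O-] | starting material
3 | 1-nitrohept-6-en-2-ol (racemic) | C=CCCCC(O)C[N+](=O)[O-] | intermediate
4 | 1-nitrohept-6-en-2-yl methanesulfonate (racemic) | C=CCCCC(OS(C)(=O)=O)C[N+](=O)[O-] | intermediate
5 | (1E)-1-nitrohepta-1,6-diene | C=CCCC/C=C/[N+](=O)[O-] | intermediate
6 | cyclopentane-1,2-dione | O=C1CCCC1=O | starting material
7 | 2-hydroxy-3-[(2R)-1-nitrohept-6-en-2-yl]cyclopent-2-en-1-one | C=CCCC[C@@H](C[N+](=O)[O-])C1=C(O)C(=O)CC1 | intermediate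
8 | (3R)-3-hydroxy-3-[(2S)-1-nitrohept-6-en-2-yl]cyclopentane-1,2-dione | C=CCCC[C@@H](C[N+](=O)[O-])[C@@]1(O)C(=O)C(=O)CC1 | intermediate
9 | (3R)-3-hydroxy-3-[(2S)-1-nitrohept-6-en-2-yl]oxane-2,6-dione | C=CCCC[C@@H](C[N+](=O)[O-])[C@@]1(O)C(=O)OC(=O)CC1 | intermediate
10 | (2R)-2-[(2S)-1-nitrohept-6-en-2-yl]-5-oxooxolane-2-carboxylic acid | C=CCCC[C@@H](C[N+](=O)[O-])[C@@]1(C(=O)O)CCC(=O)O1 | intermediate
11 | (2R)-2-[(1R)-1-carboxyhex-5-en-1-yl]-5-oxooxolane-2-carboxylic acid | C=CCCC[C@@H](C(=O)O)[C@@]1(C(=O)O)CCC(=O)O1 | intermediate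
12 | maleic anhydride | O=C1OC(=O)C=C1 | starting material
13 | benzyl alcohol | OCc1ccccc1 | starting material
14 | (2Z)-4-(benzyloxy)-4-oxobut-2-enoic acid | OC(=O)/C=C\C(=O)OCc1ccccc1 | intermediate
15 | (2E)-4-(benzyloxy)-4-oxobut-2-enoic acid | OC(=O)/C=C/C(=O)OCc1ccccc1 | intermediate
16 | benzyl 2-[(4R)-5-oxo-2-phenyl-1,3,2-dioxaborolan-4-yl]acetate | O=C(OCc1ccccc1)C[C@H]1OB(c2ccccc2)OC1=O | intermediate
17 | (2R)-4-(benzyloxy)-2-hydroxy-4-oxobutanoic acid | O=C(OCc1ccccc1)C[C@@H](O)C(=O)O | intermediate
18 | 7-bromohept-1-ene | C=CCCCCCBr | starting material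
19 | 4-benzyl 1-(hept-6-en-1-yl) (2R)-2-hydroxybutanedioate | O=C(OCc1ccccc1)C[C@@H](O)C(=O)OCCCCCC=C | intermediate
20 | (2R)-2-[(1R,5E)-11-{[(2R)-4-(benzyloxy)-2-hydroxy-4-oxobutanoyl]oxy}-1-carboxyundec-5-en-1-yl]-5-oxooxolane-2-carboxylic acid (E/Z mixture, E drawn) | O=C(OCc1ccccc1)C[C@@H](O)C(=O)OCCCCC/C=C/CCC[C@@H](C(=O)O)[C@@]1(C(=O)O)CCC(=O)O1 | intermediate
21 | (2R)-2-[(1R)-1-carboxy-11-{[(2R)-3-carboxy-2-hydroxypropanoyl]oxy}undecyl]-5-oxooxolane-2-carboxylic acid | O=C(O)C[C@@H](O)C(=O)OCCCCCCCCCC[C@@H](C(=O)O)[C@@]1(C(=O)O)CCC(=O)O1 | target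

**Totals**
Total steps: 8. Longest linear sequence: 5 (steps 1, 2, 3, 4, 8); the malate branch is steps 5, 6, 7, then 8.

**Three steps most likely to fail**

Step 6 (new hydration). The risks are competing 6-endo delivery to C3 (which would give the regioisomeric 1-benzyl malate), modest ee, and slow acyloxyboron formation; ee can be upgraded by crystallising 17 or its dicyclohexylammonium salt. The fallback uses known chemistry, sets out from 12 and returns at 17. Hydrolysis of 12 and enantioselective hydration with maleate hydratase (whole cells of Pseudomonas pseudoalcaligenes) gives (2R)-2-hydroxybutanedioic acid F1. 2,2-Dimethoxypropane/TsOH then gives 2-[(4R)-2,2-dimethyl-5-oxo-1,3-dioxolan-4-yl]acetic acid F2. Esterification with 13 (EDC, DMAP) gives benzyl 2-[(4R)-2,2-dimethyl-5-oxo-1,3-dioxolan-4-yl]acetate F3, and aqueous AcOH at 50 °C removes the acetonide to give 17.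

Step 3 (ring expansion). The risks are slow or mismatched oxidation of a dione with a branched stereogenic substituent, and interference by the acidic nitromethyl group. The fallback sets out from 7 and returns at 10, with no new compound (F0). The potassium enolate of 7 (KHMDS, THF, −78 °C) is hydroxylated with the matching enantiomer of (camphorsulfonyl)oxaziridine to give 8, which is isolated here. 30% H2O2/NaHCO3 in aqueous THF at 0 °C, then HCl, effects the same Baeyer–Villiger-type expansion through 9 to 10.

Step 2 (Michael addition). The risks are low reactivity and ee with an aliphatic nitroalkene. The fallback sets out from 5 and 6 and returns at 10. Et3N-catalysed addition gives racemic material, that is 7 together with 2-hydroxy-3-[(2S)-1-nitrohept-6-en-2-yl]cyclopent-2-en-1-one F4. The mixture is carried through step 3, where the tartrate fixes the quaternary centre as R in both antipodes. 7 gives 10, while F4 gives, through (3R)-3-hydroxy-3-[(2R)-1-nitrohept-6-en-2-yl]cyclopentane-1,2-dione F5 and (3R)-3-hydroxy-3-[(2R)-1-nitrohept-6-en-2-yl]oxane-2,6-dione F6, the diastereomer (2R)-2-[(2R)-1-nitrohept-6-en-2-yl]-5-oxooxolane-2-carboxylic acid F7. F7 is removed by chromatography or crystallisation of the dicyclohexylammonium salts, at the cost of half the material.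

**Further compounds**
F1 | step 6 | (2R)-2-hydroxybutanedioic acid | O=C(O)C[C@@H](O)C(=O)O
F2 | step 6 | 2-[(4R)-2,2-dimethyl-5-oxo-1,3-dioxolan-4-yl]acetic acid | O=C(O)C[C@H]1OC(C)(C)OC1=O
F3 | step 6 | benzyl 2-[(4R)-2,2-dimethyl-5-oxo-1,3-dioxolan-4-yl]acetate | O=C(OCc1ccccc1)C[C@H]1OC(C)(C)OC1=O
F0 | step 3 | none | none
F4 | step 2 | 2-hydroxy-3-[(2S)-1-nitrohept-6-en-2-yl]cyclopent-2-en-1-one | C=CCCC[C@H](C[N+](=O)[O-])C1=C(O)C(=O)CC1
F5 | step 2 | (3R)-3-hydroxy-3-[(2R)-1-nitrohept-6-en-2-yl]cyclopentane-1,2-dione | C=CCCC[C@H](C[N+](=O)[O-])[C@@]1(O)C(=O)C(=O)CC1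
F6 | step 2 | (3R)-3-hydroxy-3-[(2R)-1-nitrohept-6-en-2-yl]oxane-2,6-dione | C=CCCC[C@H](C[N+](=O)[O-])[C@@]1(O)C(=O)OC(=O)CC1
F7 | step 2 | (2R)-2-[(2R)-1-nitrohept-6-en-2-yl]-5-oxooxolane-2-carboxylic acid | C=CCCC[C@H](C[N+](=O)[O-])[C@@]1(C(=O)O)CCC(=O)O1
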